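A direct plan would benzoylate phloroglucinol A1 under Friedel–Crafts conditions to 2,4,6-trihydroxybenzophenone A2 and would then attach both prenyl groups to the finished aromatic core of A2.
For this, A2 would undergo a palladium-catalysed twofold O-(1,1-dimethylallyl)ation with methyl 2-methylbut-3-en-2-yl carbonate A3 to the bis-ether A4, followed by two aromatic Claisen shifts in the same pot.
Its weakest step would be the twofold O-tert-prenylation of the unprotected acylphloroglucinol A2: three phenols and the nucleophilic ring carbons would compete, C-allylation and linear ethers would have to be beaten, and nothing would enforce the pattern.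
The second would be the double Claisen cascade at 120 °C on the most advanced material: a shift could choose between ortho carbons, ortho-prenylphenols could cyclise to chromans, and A4 could not be purified first.
The third would be the separate step spent on A3, which would add a reagent but no complexity.
The plan would contain no stereocentre and no ring closure, so all its risk would lie in regiocontrol on ring A, from A1 onwards.

**Plan of the new route**
The retrosynthesis cuts ring A itself: the two ring bonds from the benzoyl-bearing carbon C1 to C2 and C6 and, one stage earlier, the bonds from C3 and C5 to the prenyl CH2 groups.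
This is possible because ring A is a benzene-1,3,5-triol, the enol form of a cyclohexane-1,3,5-trione: C2, C4 and C6 are acyl carbons, C1, C3 and C5 are enolate carbons, and the mirror plane through C1 and C4 makes C2–C6 a symmetric 2,4-diprenyl-3-oxoglutaryl unit.
Dimethyl 3-oxoglutarate is prenylated at both α-carbons, acetophenone supplies C1 with the benzoyl group already on it (first Claisen condensation, open chain), and the second Claisen condensation of the resulting tetraketide closes ring A.
The phenyl ring is bought; ring A arises in the last step, fully substituted.
No aromatic ring is prenylated and no Friedel–Crafts reaction or O-to-C shift occurs: the prenyl positions are fixed on sp3 carbons of the chain and aromatisation is the final event.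

Key step: step 3

Remark: 1,3-dicarbonyl compounds are drawn as keto forms, although they would exist as enol and diastereomer mixtures. Chain carbons of 8 are numbered from the ester carbon (C1) to the benzoyl carbon (C7).

Step 1
Reactants: 1 dimethyl 3-oxopentanedioate (dimethyl acetone-1,3-dicarboxylate); 2 1-bromo-3-methylbut-2-ene (prenyl bromide, first equivalent)
Product: 4 dimethyl 2,4-bis(3-methylbut-2-en-1-yl)-3-oxopentanedioate, via mono-prenylated diester 3 (not isolated)
Conditions: K2CO3 (3.0 equiv), 2 (2.05 equiv in all, added in two portions), acetone, 0 °C to rt
Reagents that add atoms: 1-bromo-3-methylbut-2-ene (prenyl bromide, the second equivalent of 2), CC(C)=CCBr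
Why: Twofold enolate C-alkylation of a β-keto diester (SN2 at the primary allylic bromide), in which the first equivalent of 2 gives 3 and the still unsubstituted α′-CH2 of 3 is the more acidic and less hindered site, so the second equivalent should go to C4 and not to C2; the two new stereocentres arise without control (meso and racemic forms), which is harmless because both are epimerisable and become sp2 carbons of ring A in step 3.

Step 2
Reactants: 4 dimethyl 2,4-bis(3-methylbut-2-en-1-yl)-3-oxopentanedioate; 5 acetophenone
Product: 8 methyl 2,4-bis(3-methylbut-2-en-1-yl)-3,5,7-trioxo-7-phenylheptanoate, via lithium enolate of acetophenone 6 (not isolated), via lithium mono-enolate of diester 7 (not isolated)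
Conditions: LiN(SiMe3)2 (3.5 equiv), 5 (2.4 equiv), THF, −78 °C; then 4 (1.0 equiv), −78 °C to rt; AcOH, −20 °C; pH 5 buffer
Reagents that add atoms: none
Why: Proposed new method: a crossed Claisen acylation of a ketone enolate by one ester of a symmetric β-keto diester that protects itself in the flask; the spare base turns 4 into its chelated mono-enolate 7, in which the ester at C1 is conjugated to the enolate and inert and the C3 ketone is masked, whereas the ester at C5 is insulated by the sp3 carbon C4 and stays an ordinary α-branched methyl ester, so the carbon of enolate 6 should add there, methoxide leaves, and the new 5,7-diketone (its C6 methylene is the most acidic site) is deprotonated at once by excess 6, which makes the acylation irreversible and prevents a second one; the two esters of the symmetric diester are thus distinguished without a protecting group; the closest known reaction types are the Claisen acylation of ketone enolates with esters to 1,3-diketones and polyketo-chain extensions in which the ester of an enolised β-keto ester acts as acyl donor towards a strongly basic enolate; no stereocentre of consequence is formed, and any 10 that forms in the flask is carried along.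

Step 3
Reactants: 8 methyl 2,4-bis(3-methylbut-2-en-1-yl)-3,5,7-trioxo-7-phenylheptanoate
Product: 10 clusiaphenone B, via cyclohexane-1,3,5-trione tautomer 9 (not isolated)
Conditions: Mg(OMe)2 (4 equiv), degassed MeOH, Ar, reflux; then cold 0.5 M HCl
Reagents that add atoms: none
Why: Mg(OMe)2 deprotonates the most acidic position of 8, the C6 methylene between the C5 and C7 ketones, and the magnesium-chelated enolate carbon attacks the ester carbon C1; loss of methoxide gives trione 9, which enolises three times to the aromatic ring A and is held as its magnesium phenoxide, so the closure is irreversible. The reaction type is the base-induced Claisen (Dieckmann-type) cyclisation of 3,5,7-trioxoalkanoates to acylphloroglucinols, the laboratory counterpart of the folding of a benzoyl-primed tetraketide. Ring A closes by a 6-exo-trig acyl substitution between chain carbons C6 and C1, allowed for the enolate in either form (enol double bond towards C5 inside the new ring or towards C7 outside it). No stereocentre is formed; the two epimerisable centres of 8 (C2 and C4) become the sp2 ring carbons that carry the prenyl groups. The step needs C-acylation at C6 to win over aldol attack of C2 on the C7 ketone, over O-acylation by the C5 enolate oxygen and over chain cleavage: the prenyl group on C2 makes the aldol adduct a quaternary β-hydroxy ketone that cannot aromatise by loss of water and reverts, lactonisation to the 2-pyranone is reversible in methoxide whereas C-acylation is withdrawn by aromatisation, and chelation keeps every ketone enolised and so safe from retro-Claisen attack, while methoxide on a methyl ester makes transesterification invisible. The prenyl groups are inert to these conditions and to the cold dilute acid of the work-up.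

**Compound list**
1 | dimethyl 3-oxopentanedioate (dimethyl acetone-1,3-dicarboxylate) | COC(=O)CC(=O)CC(=O)OC | starting material
2 | 1-bromo-3-methylbut-2-ene (prenyl bromide) | CC(C)=CCBr | starting material
3 | dimethyl 2-(3-methylbut-2-en-1-yl)-3-oxopentanedioate, racemic, epimerisable | COC(=O)C(CC=C(C)C)C(=O)CC(=O)OC | intermediate
4 | dimethyl 2,4-bis(3-methylbut-2-en-1-yl)-3-oxopentanedioate, meso and racemic forms, epimerisable | COC(=O)C(CC=C(C)C)C(=O)C(CC=C(C)C)C(=O)OC | intermediate
5 | acetophenone (1-phenylethan-1-one) | CC(=O)c1ccccc1 | starting material
6 | lithium 1-phenylethen-1-olate | [Li+].[O-]C(=C)c1ccccc1 | intermediate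
7 | lithium (2Z)-1,5-dimethoxy-2,4-bis(3-methylbut-2-en-1-yl)-1,5-dioxopent-2-en-3-olate (chelated mono-enolate of 4) | [Li+].COC(=O)/C(CC=C(C)C)=C(\[O-])C(CC=C(C)C)C(=O)OC | intermediate
8 | methyl 2,4-bis(3-methylbut-2-en-1-yl)-3,5,7-trioxo-7-phenylheptanoate, diastereomer and enol mixture | COC(=O)C(CC=C(C)C)C(=O)C(CC=C(C)C)C(=O)CC(=O)c1ccccc1 | intermediate
9 | 2-benzoyl-4,6-bis(3-methylbut-2-en-1-yl)cyclohexane-1,3,5-trione (keto tautomer of 10) | O=C(c1ccccc1)C1C(=O)C(CC=C(C)C)C(=O)C(CC=C(C)C)C1=O | intermediate
10 | clusiaphenone B, phenyl[2,4,6-trihydroxy-3,5-bis(3-methylbut-2-en-1-yl)phenyl]methanone, achiral | CC(C)=CCc1c(O)c(CC=C(C)C)c(O)c(C(=O)c2ccccc2)c1O | target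

Total step count: 3. Longest linear sequence: 3 steps (1 to 4 to 8 to 10).

**Steps most likely to fail**

Step 2 (bears the label). Enolate 6 may act only as a base, removing the C4 proton of 7 to give the unreactive bis-enolate. Attack at the hindered α-branched ester may be slower than self-condensation of acetophenone, so that 4 is recovered. The fallback uses known polyanion chemistry, sets out from 2 and returns at 8. Methyl acetoacetate would be converted into its dianion (NaH, then n-BuLi, THF, 0 °C) and alkylated at the γ-carbon with 2 to give methyl 7-methyl-3-oxooct-6-enoate F1. Enolate alkylation at the α-carbon with a second equivalent of 2 (K2CO3, acetone) would give methyl 7-methyl-2-(3-methylbut-2-en-1-yl)-3-oxooct-6-enoate F2. The dianion of F2 (LiN(i-Pr)2, 2.2 equiv) would be acylated at its γ-carbon with N-methoxy-N-methylacetamide to give methyl 2,4-bis(3-methylbut-2-en-1-yl)-3,5-dioxohexanoate F3. The trianion of F3 (LiN(i-Pr)2, 4.4 equiv) would then be benzoylated at the terminal methyl carbon with methyl benzoate to give 8. Each C–C bond would be made by the terminal carbanion of a polyanion, so proton transfer to the acyl donor could not interfere.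

Step 3. The open-chain tetraketide may be lost before C-acylation, by retro-Claisen cleavage with methoxide or by cyclodehydration on isolation. O-acylation to the 2-pyranone or aldol closure at C7 may also divert the chain. The fallback sets out from 8 and returns at 10, with ring A arising by ring transformation of a heterocycle. Heating 8 with DBU in toluene (80 °C) would lactonise the 3,5-dioxo ester part with loss of methanol to 4-hydroxy-3,5-bis(3-methylbut-2-en-1-yl)-6-(2-oxo-2-phenylethyl)-2H-pyran-2-one F4. F4 is an isomer of the target that should be storable and purifiable, and its C3 carbonyl is part of a vinylogous acid and shielded from cleavage. F4 would then be treated with Mg(OMe)2 in methanol at reflux. The lactone would open to the magnesium chelate of the chain only in low stationary concentration, and C-acylation and aromatisation would give 10.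

Step 1. A third alkylation at an already substituted α-carbon, geminal dialkylation at C2 and O-prenylation may give mixtures that are hard to separate from 4. The fallback sets out from 2 and returns at 4, with each prenyl group placed on a malonate. Dimethyl malonate (in excess, NaH, THF) would be alkylated with 2 to dimethyl 2-(3-methylbut-2-en-1-yl)propanedioate F5. Half-saponification (KOH, 1 equiv, MeOH) would give 3-methoxy-2-(3-methylbut-2-en-1-yl)-3-oxopropanoic acid F6. One portion of F6 would be activated with 1,1′-carbonyldiimidazole to methyl 2-(1H-imidazole-1-carbonyl)-5-methylhex-4-enoate F7. F7 would be condensed with a second portion of F6 in the presence of MgCl2 and Et3N (decarboxylative Claisen condensation of a malonic half-ester) to give 4.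

**Further compounds**
F1 | step 2 | methyl 7-methyl-3-oxooct-6-enoate | COC(=O)CC(=O)CCC=C(C)C
F2 | step 2 | methyl 7-methyl-2-(3-methylbut-2-en-1-yl)-3-oxooct-6-enoate | COC(=O)C(CC=C(C)C)C(=O)CCC=C(C)C
F3 | step 2 | methyl 2,4-bis(3-methylbut-2-en-1-yl)-3,5-dioxohexanoate | COC(=O)C(CC=C(C)C)C(=O)C(CC=C(C)C)C(C)=O
F4 | step 3 | 4-hydroxy-3,5-bis(3-methylbut-2-en-1-yl)-6-(2-oxo-2-phenylethyl)-2H-pyran-2-one | O=C(CC1=C(CC=C(C)C)C(O)=C(CC=C(C)C)C(=O)O1)c1ccccc1
F5 | step 1 | dimethyl 2-(3-methylbut-2-en-1-yl)propanedioate | COC(=O)C(CC=C(C)C)C(=O)OC
F6 | step 1 | 3-methoxy-2-(3-methylbut-2-en-1-yl)-3-oxopropanoic acid | COC(=O)C(CC=C(C)C)C(=O)O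
F7 | step 1 | methyl 2-(1H-imidazole-1-carbonyl)-5-methylhex-4-enoate | COC(=O)C(CC=C(C)C)C(=O)n1ccnc1
A1 | direct plan | phloroglucinol (benzene-1,3,5-triol) | Oc1cc(O)cc(O)c1
A2 | direct plan | 2,4,6-trihydroxybenzophenone | O=C(c1ccccc1)c1c(O)cc(O)cc1O
A3 | direct plan | methyl 2-methylbut-3-en-2-yl carbonate | COC(=O)OC(C)(C)C=C
A4 | direct plan | [2-hydroxy-4,6-bis(2-methylbut-3-en-2-yloxy)phenyl](phenyl)methanone | O=C(c1ccccc1)c1c(O)cc(OC(C)(C)C=C)cc1OC(C)(C)C=C
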